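The constants come first, and the two earlier runs hold what is needed for a first pair of them.

| setting | teal | ochre | north | north-east |
|---|---|---|---|---|
| X | 10 mM | 10 mM | 10 mM | 10 mM |
| D | 6.2 mM | 27 mM | 10.5 mM | 40.0 mM |
| Z | 0.50 mM | 0.50 mM | 0.500 mM | 0.500 mM |
| temperature | 15 °C | 40 °C |  |  |
| remark | run made earlier | run made earlier | at 20 °C until 3.0 min, from then on at 60 °C | at 20 °C throughout |
| time |  |  | 6.0 min | 1.5 min |

teal run (percent of the X charged)

| time / min | G / % | X / % |
|---|---|---|
| 0.500 | 12 | 81 |
| 0.667 | 13 | 78 |
| 1.00 | 21 | 71 |
| 1.50 | 24 | 68 |
| 2.50 | 33 | 57 |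
| 4.00 | 38 | 51 |
| 6.00 | 41 | 43 |

ochre run (percent of the X charged)

| time / s | G / % | X / % |
|---|---|---|
| 12.0 | 51 | 32 |
| 15.0 | 58 | 30 |
| 20.0 | 61 | 24 |
| 30.0 | 68 | 17 |
| 60.0 | 71 | 6 |
| 80.0 | 72 | 7 |
| 120 | 78 | 0 |

(readings scatter by 2 percentage points)

* the winner by amount of G, in percent of the X charged; "neither" if no more than 2 percentage points parts them (north / north-east / neither)
* how much G is there at the end, in percent of the X charged: north
* how much G is there at the end, in percent of the X charged: north-east

What does the first reading of each run give? With D taken at its charge, the fall of X gives a constant of 0.0680 mM⁻¹ min⁻¹ in teal and 0.211 mM⁻¹ min⁻¹ in ochre, both readings with their scatter.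

And at 20 °C? Interpolating the logarithm in temperature gives 0.0853 mM⁻¹ min⁻¹.

What is the zero of your scale? Equal charges of X and D, because the two then fall together, and north stands close to that at 1.05 equivalents. One over the constant times the charge of X gives 1.17 min, the equal-charge half-time.

What stands in north at the change of temperature? The X left is one over one plus time over half-time, so 28.1% after 3.0 min. Teal's last reading sends 71.9% of the lost X to G, so I expect G near 51.7% at that moment.

And after that? This is the weak spot: both runs stayed cooler than 60 °C, so I give no figure for the hot part of north.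

And north-east? At 4.00 equivalents it lies far from the zero, and with D taken at its charge the loss of X is pseudo-first-order. Its half-time with D held at its charge is 0.203 min, and 7.39 such half-times fit into 1.5 min, but that count holds only while D stays near its charge, so I give no figure for the X left. Ochre's last reading, with X at 0%, suggests G near 78% for north-east. My figure for north belongs to the change of temperature and not to its end, with 28.1% of the X still to react by my reckoning, so the two can't be compared and I name no winner.

The forecast says north-east, with 60% for north and 76% for north-east, and of the hot stage: “At 60 °C the catalyst dies within seconds, so the heating step adds little.”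

The flasks give north-east as the winner, with 50.0% of G in north and 81.9% in north-east.

    X + G → J (k = 2.21 M⁻¹ min⁻¹, Ea = 68.0 kJ mol⁻¹)
    X + Z → E (k = 1120 M⁻¹ min⁻¹, Ea = 53.0 kJ mol⁻¹)
    2 D → L (k = 13.6 M⁻¹ min⁻¹, Ea = 52.0 kJ mol⁻¹)
    X + D → Q, rate k4*[X] as long as [D] is above zero (k = 0.0543 min⁻¹, Ea = 96.0 kJ mol⁻¹)
    X + D → G (k = 70.6 M⁻¹ min⁻¹, Ea = 45.0 kJ mol⁻¹)
    (constants at 20 °C)

In north the equal-charge half-time of 1.17 min stands against 13 min, the half-life of X by the step to Q at 0.644 min, which is about ten times longer. After half of the time, at 3.00 min, the step to G has 97% of its turnover up to the end behind it and the step to Q 31%, and at the end, at 6.00 min, north holds 26.4% of Q. In north-east the same half-time, scaled to the charge of D, is 0.203 min, shorter than the time of 1.5 min, and Q ends at 2.50%.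

The earlier runs and the new flask stem from a simulated flask with made-up constants; the scatter is artificial.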